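Ring A is a resorcinol whose carbons C1 (aroyl-bearing), C2 (ethyl-bearing), C4 and C6 (oxygenated) repeat the 1,3-spacing of a poly-β-carbonyl chain, so the route rests on cutting the C1–C2 bond of ring A. A single base-induced aldol condensation of an open-chain aryl tetraketone makes that bond, closes and aromatizes ring A, and delivers the crowded tetra-ortho-substituted benzophenone without any aryl–carbonyl coupling. The precursor is 1-(2-ethenyl-4,6-dimethoxyphenyl)nonane-1,3,5,7-tetraone. Ring B is preformed, its phenols are masked as methyl ethers, and it carries an inert vinyl group that later provides the CH2 link and C6 of the 4-hydroxy-2-pyranone (ring C).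

Key step: step 6

Remark: all poly-β-carbonyl compounds are drawn in their keto forms although they exist largely as enols. The target has no stereocentre, so no stereocontrol is needed.

Step 1
Reactants: 1 pentane-2,4-dione; 2 methyl propanoate
Product: 4 octane-2,4,6-trione, via pentane-2,4-dione dilithium dianion 3 (not isolated)
Conditions: 1 (2 equiv), LiN(i-Pr)2 (4 equiv), THF, 0 °C; then 2 (1 equiv), 0 °C → rt; 2 M HCl
Reagents that add atoms: none
Why: Claisen-type acylation of a 1,3-diketone dianion, in which the terminal CH2 carbanion of 3 is the most nucleophilic site and attacks the ester carbonyl, while the second equivalent of 3 deprotonates the more acidic triketone as it forms and so shields it from further attack.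

Step 2
Reactants: 5 1-bromo-3,5-dimethoxybenzene
Product: 7 2-bromo-4,6-dimethoxybenzaldehyde, via aryl iminium chloride 6 (not isolated)
Conditions: POCl3, DMF, 0 → 90 °C; then ice-water
Reagents that add atoms: N,N-dimethylformamide CN(C)C=O; water O
Why: Vilsmeier–Haack formylation, in which the chloroiminium ion attacks the ring carbon para to one methoxy group and ortho to the other (next to bromine) rather than the carbon squeezed between both methoxy groups, and water then hydrolyses iminium salt 6.

Step 3
Reactants: 7 2-bromo-4,6-dimethoxybenzaldehyde; 8 potassium ethenyltrifluoroborate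
Product: 9 2-ethenyl-4,6-dimethoxybenzaldehyde
Conditions: PdCl2 (cat.), PPh3 (cat.), Cs2CO3 (3 equiv), THF/H2O 9:1, 85 °C (sealed)
Reagents that add atoms: none
Why: Suzuki–Miyaura vinylation, in which zerovalent palladium formed in the flask inserts into the C–Br bond activated by the ortho formyl group and the slowly hydrolysed trifluoroborate transfers the vinyl group without touching the non-enolizable aldehyde.

Step 4
Reactants: 9 2-ethenyl-4,6-dimethoxybenzaldehyde
Product: 10 2-ethenyl-4,6-dimethoxybenzoic acid
Conditions: NaClO2, NaH2PO4, 2-methylbut-2-ene (large excess), t-BuOH/H2O, 0 °C → rt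
Reagents that add atoms: sodium chlorite [Na+].[O-]Cl=O
Why: Pinnick oxidation, in which chlorous acid adds to the formyl group and fragments to the acid, and the excess trisubstituted alkene traps the hypochlorous acid before it can chlorinate the electron-rich ring or attack the styrene.

Step 5
Reactants: 10 2-ethenyl-4,6-dimethoxybenzoic acid; 4 octane-2,4,6-trione
Product: 13 1-(2-ethenyl-4,6-dimethoxyphenyl)nonane-1,3,5,7-tetraone, via acyl imidazolide 11 (not isolated), via trione trilithium trianion 12 (not isolated)
Conditions: 10, 1,1'-carbonyldiimidazole (CDI, 1.0 equiv), THF, rt, CO2 purged with Ar; added at −78 °C to 12 [from 4 (3 equiv), LiN(i-Pr)2 (9 equiv), THF, 0 °C]; → 0 °C; cold 1 M HCl; excess 4 removed under high vacuum, no silica gel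
Reagents that add atoms: none
Why: Claisen-type C-acylation of a 1,3,5-triketone trianion, in which the third deprotonation occurs at the less substituted CH3 terminus, this primary carbanion is the most reactive site of 12, the twisted N-acylimidazole 11 is a much better acyl donor than an alkyl ester of this doubly ortho-substituted acid, and the excess of 12 takes up the protons of free imidazole and of the new C2 methylene group.

Step 6
Reactants: 13 1-(2-ethenyl-4,6-dimethoxyphenyl)nonane-1,3,5,7-tetraone
Product: 15 (2-ethenyl-4,6-dimethoxyphenyl)(2-ethyl-4,6-dihydroxyphenyl)methanone, via cyclic ketol 14 (not isolated)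
Conditions: 1 M aq KOH, Ar, rt; then 1 M HCl, 0 °C
Reagents that add atoms: none
Why: Hydroxide turns 13 into its polyenolate, chain carbon C2 (the CH2 between the aroyl C1 and the C3 carbonyl) adds to the C7 propionyl carbonyl to give ketol 14, and E1cB loss of water followed by enolization at C3 and C5 gives the resorcinol, an irreversible aromatization that drains the preceding equilibria. The closest known reaction type is the base-induced intramolecular aldol condensation of 1-aryl-1,3,5,7-tetraketones to 2-acylresorcinols, a known biomimetic polyketide cyclization. Ring A (chain atoms C2–C7) closes in a 6-exo-trig mode with respect to C7=O, and the closure is allowed whether the C2 enolate is drawn towards C3 (enolendo) or towards C1 (enolexo). No stereocentre is created in the product, because the two centres of 14 disappear on aromatization. The step needs C2→C7 closure in preference to three alternatives: the C6→C1 aldol leading to a biaryl propiophenone is slowed because C1 is an aryl ketone blocked on both sides by the ortho OMe and vinyl groups of ring B, the C8→C3 aldol fails because the ethyl CH2 is only singly activated and is not enolized by aqueous hydroxide, and O-cyclization to a 4-pyranone requires acid. The vinyl and methyl ether groups are inert to cold alkali, and working at room temperature keeps the new ortho phenoxide from displacing the neighbouring ring B methoxy group (xanthone closure).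

Step 7
Reactants: 15 (2-ethenyl-4,6-dimethoxyphenyl)(2-ethyl-4,6-dihydroxyphenyl)methanone
Product: 16 (2-ethenyl-4,6-dimethoxyphenyl)(2-ethyl-4,6-dimethoxyphenyl)methanone
Conditions: MeI, K2CO3, DMF, rt
Reagents that add atoms: iodomethane CI
Why: Williamson-type O-methylation, in which both phenoxides, including the hydrogen-bonded one ortho to the ketone, are alkylated by SN2 attack at a temperature where xanthone closure does not compete, and four identical ethers allow a single final deprotection.

Step 8
Reactants: 16 (2-ethenyl-4,6-dimethoxyphenyl)(2-ethyl-4,6-dimethoxyphenyl)methanone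
Product: 18 (2-ethyl-4,6-dimethoxyphenyl)[2-(2-hydroxyethyl)-4,6-dimethoxyphenyl]methanone, via B-alkyl-9-BBN adduct 17 (not isolated)
Conditions: 9-BBN (9-borabicyclo[3.3.1]nonane), THF, rt → 50 °C; then 30% H2O2, 3 M NaOH, 0 °C → rt
Reagents that add atoms: hydrogen peroxide OO
Why: Hydroboration–oxidation, in which the bulky borane places boron on the terminal styrene carbon (anti-Markovnikov), leaves untouched the electron-rich diaryl ketone blocked by four ortho substituents, and alkaline peroxide replaces boron by hydroxyl.

Step 9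
Reactants: 18 (2-ethyl-4,6-dimethoxyphenyl)[2-(2-hydroxyethyl)-4,6-dimethoxyphenyl]methanone
Product: 20 2-[2-(2-ethyl-4,6-dimethoxybenzoyl)-3,5-dimethoxyphenyl]acetic acid, via arylacetaldehyde 19 (not isolated)
Conditions: 2,2,6,6-tetramethylpiperidin-1-oxyl (TEMPO, cat.), PhI(OAc)2 (2.5 equiv), MeCN/H2O 1:1, rt
Reagents that add atoms: water O
Why: Oxoammonium-mediated (TEMPO/PhI(OAc)2) oxidation, in which the primary alcohol gives aldehyde 19 and its hydrate is oxidised on to the acid in the aqueous medium, under chlorine-free conditions that spare the methoxyarenes.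

Step 10
Reactants: 20 2-[2-(2-ethyl-4,6-dimethoxybenzoyl)-3,5-dimethoxyphenyl]acetic acid; 21 2,2,6-trimethyl-4H-1,3-dioxin-4-one
Product: 24 6-{3-[2-(2-ethyl-4,6-dimethoxybenzoyl)-3,5-dimethoxyphenyl]-2-oxopropyl}-2,2-dimethyl-4H-1,3-dioxin-4-one, via arylacetyl imidazolide 22 (not isolated), via dioxinone lithium dienolate 23 (not isolated)
Conditions: 20, CDI (1.0 equiv), THF, rt, CO2 purged with Ar; added at −78 °C to 23 [from 21 (3.5 equiv), LiN(SiMe3)2 (3.5 equiv), THF, −78 °C]; → −20 °C; 1 M HCl
Reagents that add atoms: none
Why: Claisen-type γ-acylation of a vinylogous ester enolate, in which dienolate 23 reacts with acyl donors at its exocyclic CH2 terminus, its excess covers the protons of imidazole and of the β-dicarbonyl product, and the tetra-ortho-substituted benzophenone carbonyl is too hindered to be attacked.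

Step 11
Reactants: 24 6-{3-[2-(2-ethyl-4,6-dimethoxybenzoyl)-3,5-dimethoxyphenyl]-2-oxopropyl}-2,2-dimethyl-4H-1,3-dioxin-4-one
Product: 26 6-{[2-(2-ethyl-4,6-dimethoxybenzoyl)-3,5-dimethoxyphenyl]methyl}-4-hydroxy-2H-pyran-2-one, via acylketene 25 (not isolated)
Conditions: toluene, 110 °C
Reagents that add atoms: none
Why: Thermal retro-hetero-Diels–Alder reaction followed by acylketene trapping, in which loss of acetone gives 25 and the enol oxygen of its distal ketone adds to the ketene carbon in a six-membered closure that gives ring C under neutral conditions.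

Step 12
Reactants: 26 6-{[2-(2-ethyl-4,6-dimethoxybenzoyl)-3,5-dimethoxyphenyl]methyl}-4-hydroxy-2H-pyran-2-one
Product: 27 6-{[2-(2-ethyl-4,6-dihydroxybenzoyl)-3,5-dihydroxyphenyl]methyl}-4-hydroxy-2H-pyran-2-one
Conditions: BBr3 (12 equiv), CH2Cl2, −78 °C → rt; then ice-water
Reagents that add atoms: none
Why: Lewis-acid aryl methyl ether cleavage, in which BBr3 binds each ether oxygen, bromide removes the methyl group by SN2 attack and hydrolysis of the aryl borates frees the four phenols, while the pyranone (merely bound as its borate) and the hindered ketone should survive.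

Compound list
1 | pentane-2,4-dione | CC(=O)CC(C)=O | starting material
2 | methyl propanoate | CCC(=O)OC | starting material
3 | dilithium dianion of pentane-2,4-dione (formed in the flask) | [Li+].[Li+].C=C([O-])C=C(C)[O-] | intermediate
4 | octane-2,4,6-trione | CCC(=O)CC(=O)CC(C)=O | intermediate
5 | 1-bromo-3,5-dimethoxybenzene | COc1cc(Br)cc(OC)c1 | starting material
6 | (2-bromo-4,6-dimethoxyphenyl)methylidene(dimethyl)ammonium chloride (formed in the flask) | COc1cc(Br)c(C=[N+](C)C)c(OC)c1.[Cl-] | intermediate
7 | 2-bromo-4,6-dimethoxybenzaldehyde | COc1cc(Br)c(C=O)c(OC)c1 | intermediate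
8 | potassium ethenyltrifluoroborate | [K+].C=C[B-](F)(F)F | starting material
9 | 2-ethenyl-4,6-dimethoxybenzaldehyde | COc1cc(C=C)c(C=O)c(OC)c1 | intermediate
10 | 2-ethenyl-4,6-dimethoxybenzoic acid | COc1cc(C=C)c(C(=O)O)c(OC)c1 | intermediate
11 | (2-ethenyl-4,6-dimethoxyphenyl)(1H-imidazol-1-yl)methanone (formed in the flask) | COc1cc(C=C)c(C(=O)n2ccnc2)c(OC)c1 | intermediate
12 | trilithium trianion of octane-2,4,6-trione, deprotonated at C1, C3 and C5 (formed in the flask) | [Li+].[Li+].[Li+].C=C([O-])C=C([O-])C=C([O-])CC | intermediate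
13 | 1-(2-ethenyl-4,6-dimethoxyphenyl)nonane-1,3,5,7-tetraone | CCC(=O)CC(=O)CC(=O)CC(=O)c1c(OC)cc(OC)cc1C=C | intermediate
14 | 4-(2-ethenyl-4,6-dimethoxybenzoyl)-5-ethyl-5-hydroxycyclohexane-1,3-dione, transient mixture of diastereomers (formed in the flask) | CCC1(O)CC(=O)CC(=O)C1C(=O)c1c(OC)cc(OC)cc1C=C | intermediate
15 | (2-ethenyl-4,6-dimethoxyphenyl)(2-ethyl-4,6-dihydroxyphenyl)methanone | CCc1cc(O)cc(O)c1C(=O)c1c(OC)cc(OC)cc1C=C | intermediate
16 | (2-ethenyl-4,6-dimethoxyphenyl)(2-ethyl-4,6-dimethoxyphenyl)methanone | CCc1cc(OC)cc(OC)c1C(=O)c1c(OC)cc(OC)cc1C=C | intermediate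
17 | {2-[2-(9-borabicyclo[3.3.1]nonan-9-yl)ethyl]-4,6-dimethoxyphenyl}(2-ethyl-4,6-dimethoxyphenyl)methanone (formed in the flask) | CCc1cc(OC)cc(OC)c1C(=O)c1c(OC)cc(OC)cc1CCB1C2CCCC1CCC2 | intermediate
18 | (2-ethyl-4,6-dimethoxyphenyl)[2-(2-hydroxyethyl)-4,6-dimethoxyphenyl]methanone | CCc1cc(OC)cc(OC)c1C(=O)c1c(OC)cc(OC)cc1CCO | intermediate
19 | 2-[2-(2-ethyl-4,6-dimethoxybenzoyl)-3,5-dimethoxyphenyl]acetaldehyde (formed in the flask) | CCc1cc(OC)cc(OC)c1C(=O)c1c(OC)cc(OC)cc1CC=O | intermediate
20 | 2-[2-(2-ethyl-4,6-dimethoxybenzoyl)-3,5-dimethoxyphenyl]acetic acid | CCc1cc(OC)cc(OC)c1C(=O)c1c(OC)cc(OC)cc1CC(=O)O | intermediate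
21 | 2,2,6-trimethyl-4H-1,3-dioxin-4-one | CC1=CC(=O)OC(C)(C)O1 | starting material
22 | 2-[2-(2-ethyl-4,6-dimethoxybenzoyl)-3,5-dimethoxyphenyl]-1-(1H-imidazol-1-yl)ethan-1-one (formed in the flask) | CCc1cc(OC)cc(OC)c1C(=O)c1c(OC)cc(OC)cc1CC(=O)n1ccnc1 | intermediate
23 | lithium 2,2-dimethyl-6-methylidene-6H-1,3-dioxin-4-olate (formed in the flask) | [Li+].C=C1C=C([O-])OC(C)(C)O1 | intermediate
24 | 6-{3-[2-(2-ethyl-4,6-dimethoxybenzoyl)-3,5-dimethoxyphenyl]-2-oxopropyl}-2,2-dimethyl-4H-1,3-dioxin-4-one | CCc1cc(OC)cc(OC)c1C(=O)c1c(OC)cc(OC)cc1CC(=O)CC1=CC(=O)OC(C)(C)O1 | intermediate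
25 | 6-[2-(2-ethyl-4,6-dimethoxybenzoyl)-3,5-dimethoxyphenyl]hex-1-ene-1,3,5-trione, the acylketene (formed in the flask) | CCc1cc(OC)cc(OC)c1C(=O)c1c(OC)cc(OC)cc1CC(=O)CC(=O)C=C=O | intermediate
26 | 6-{[2-(2-ethyl-4,6-dimethoxybenzoyl)-3,5-dimethoxyphenyl]methyl}-4-hydroxy-2H-pyran-2-one | CCc1cc(OC)cc(OC)c1C(=O)c1c(OC)cc(OC)cc1Cc1cc(O)cc(=O)o1 | intermediate
27 | 6-{[2-(2-ethyl-4,6-dihydroxybenzoyl)-3,5-dihydroxyphenyl]methyl}-4-hydroxy-2H-pyran-2-one | CCc1cc(O)cc(O)c1C(=O)c1c(O)cc(O)cc1Cc1cc(O)cc(=O)o1 | target

Total step count: 12. Longest linear sequence: 11 steps (5 to 27, steps 2–12). Step 1 is the only side branch.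

Steps most likely to fail

Step 5.
- What may go wrong: attack on the doubly ortho-substituted acyl carbon may be too slow, so that proton transfer and O-acylation of the polyanion take over.
- Fallback: it sets out from aldehyde 9 and trione 4, makes step 4 unnecessary, and comes back at 13. Trianion 12, generated as before, is added at −78 °C to the much more accessible formyl group of 9 in an aldol-type polyanion addition. This should give racemic 1-(2-ethenyl-4,6-dimethoxyphenyl)-1-hydroxynonane-3,5,7-trione F1 after a cold, weakly acidic quench. Oxidation of this β-hydroxy ketone with 2-iodoxybenzoic acid (IBX) in refluxing EtOAc, a known way to 1,3-diketones, should then give 13.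

Step 6.
- What may go wrong: the chain may fold in the wrong sense, or hydroxide may cleave it by retro-Claisen fragmentation before it closes.
- Fallback: it gives up the biomimetic closure, builds the benzophenone from two preformed rings, sets out from aldehyde 9 and comes back at 16. Commercial 1-ethyl-3,5-dimethoxybenzene (CCc1cc(OC)cc(OC)c1) is brominated with N-bromosuccinimide in MeCN at 0 °C, para to one methoxy group and next to the ethyl group, to give 2-bromo-1-ethyl-3,5-dimethoxybenzene F2. Bromine–lithium exchange with n-BuLi in THF at −78 °C gives (2-ethyl-4,6-dimethoxyphenyl)lithium F3. Addition of F3 to 9 and a water quench give racemic (2-ethenyl-4,6-dimethoxyphenyl)(2-ethyl-4,6-dimethoxyphenyl)methanol F4. Oxidation with the triacetoxy periodinane DMP in CH2Cl2 should then give 16.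

Step 10.
- What may go wrong: the basic dienolate may remove the acidic benzylic proton of the activated acid instead of adding to it, or the activated acyl group may close onto the neighbouring ketone oxygen.
- Fallback: it replaces the lithium enolate by a neutral silyl nucleophile, sets out from acid 20 and comes back at 26. Treatment with (COCl)2 and catalytic DMF in CH2Cl2 at 0 °C gives 2-[2-(2-ethyl-4,6-dimethoxybenzoyl)-3,5-dimethoxyphenyl]acetyl chloride F5. This is treated without base with commercial 1-methoxy-1,3-bis(trimethylsilyloxy)buta-1,3-diene in CH2Cl2, −78 → 20 °C. Attack through the terminal diene carbon and aqueous work-up should give methyl 6-[2-(2-ethyl-4,6-dimethoxybenzoyl)-3,5-dimethoxyphenyl]-3,5-dioxohexanoate F6. DBU in refluxing toluene then lactonizes F6 through the C5 enol oxygen to 26.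

Further compounds
F1 | step 5 | 1-(2-ethenyl-4,6-dimethoxyphenyl)-1-hydroxynonane-3,5,7-trione (racemic) | CCC(=O)CC(=O)CC(=O)CC(O)c1c(OC)cc(OC)cc1C=C
F2 | step 6 | 2-bromo-1-ethyl-3,5-dimethoxybenzene | CCc1cc(OC)cc(OC)c1Br
F3 | step 6 | (2-ethyl-4,6-dimethoxyphenyl)lithium | [Li]c1c(CC)cc(OC)cc1OC
F4 | step 6 | (2-ethenyl-4,6-dimethoxyphenyl)(2-ethyl-4,6-dimethoxyphenyl)methanol (racemic) | CCc1cc(OC)cc(OC)c1C(O)c1c(OC)cc(OC)cc1C=C
F5 | step 10 | 2-[2-(2-ethyl-4,6-dimethoxybenzoyl)-3,5-dimethoxyphenyl]acetyl chloride | CCc1cc(OC)cc(OC)c1C(=O)c1c(OC)cc(OC)cc1CC(=O)Cl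
F6 | step 10 | methyl 6-[2-(2-ethyl-4,6-dimethoxybenzoyl)-3,5-dimethoxyphenyl]-3,5-dioxohexanoate | CCc1cc(OC)cc(OC)c1C(=O)c1c(OC)cc(OC)cc1CC(=O)CC(=O)CC(=O)OC
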